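**Plan**
1. Retrosynthesis: remove the O–CH3 group and lower C4 to the acyloin 18. Then join C4 to C8, so that the ring C1–C2–C3–C4–C5–C8 shrinks to a cyclopentanone C1–C2–C3–C4–C8 fused to a cyclopropane C4–C5–C8 (tricycle 16).
2. Enabling feature: C8=O and C3 (an enol-ether carbon, that is a masked ketone) stand 1,4 to each other across C5–C4. This is the retron of a 2-siloxycyclopropyl ketone, and C4–C8 is its donor–acceptor bond.
3. Further cuts: C4–C5 and C4–C8 (keto-carbene plus silyl enol ether C5=C8), C6–aryl (cuprate), C1–allyl and C1–C2 (enolate alkylations), C7–CH3 (cuprate).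
4. Forward order: the ring C1–C8–C5–C6–C7 comes from cyclopentenone 1 and is fully substituted first. Cyclopropanation then closes the cyclopentanone and the cyclopropane together, and ring expansion gives the bicyclo[3.2.1]octane.
5. Stereochemistry: the single centre of (S)-1 directs CH3 (anti). CH3 then directs allyl and aryl (both anti), the tether directs the carbene, and the bridgeheads follow.

Key step: step 9

Remark: C1–C8 are the core atoms of the target throughout (C1 allyl, C3 OMe, C4 and C8 C=O, C6 aryl, C7 methyl). Both enantiomers of 1 are taken as commercial. The C4 carbinol centre of 18 is drawn as the expected exo alcohol and is erased in step 10.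

Step 1
Reactants: 1 (S)-4-(tert-butyldimethylsilyloxy)cyclopent-2-en-1-one
Product: 2 (3S,4S)-4-(tert-butyldimethylsilyloxy)-3-methylcyclopentan-1-one (methyl trans to OTBS)
Conditions: MeLi (2 equiv), CuI, Et2O, 0 °C; 1, −78 °C; aq NH4Cl
Reagents that add atoms: lithium dimethylcuprate [Li+].C[Cu-]C
Why: Gilman cuprate 1,4-addition to a 4-silyloxycyclopentenone takes place anti to the silyloxy group, which sets the methyl-bearing centre (C7).

Step 2
Reactants: 2 (3S,4S)-4-(tert-butyldimethylsilyloxy)-3-methylcyclopentan-1-one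
Product: 3 (S)-4-methylcyclopent-2-en-1-one
Conditions: DBU, CH2Cl2, 0 °C, short contact
Reagents that add atoms: none
Why: E1cB β-elimination of silanolate from the β-silyloxy ketone moves the enone to the other side of the ring and should leave the methyl centre, now γ to the carbonyl, untouched if base contact is short.

Step 3
Reactants: 4 2-methoxypropene
Product: 5 3-bromo-2-methoxyprop-1-ene (2-methoxyallyl bromide)
Conditions: NBS, CH2Cl2–pentane, 0 °C; used freshly distilled
Reagents that add atoms: N-bromosuccinimide O=C1CCC(=O)N1Br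
Why: Electrophilic bromination of the enol ether, followed by loss of a methyl proton from the oxocarbenium ion (addition–elimination), is the known preparation of this acetonyl-cation equivalent; no stereocentre is formed.

Step 4
Reactants: 3 (S)-4-methylcyclopent-2-en-1-one; 5 3-bromo-2-methoxyprop-1-ene
Product: 6 (4R,5S)-5-(2-methoxyprop-2-en-1-yl)-4-methylcyclopent-2-en-1-one
Conditions: LDA, THF, −78 °C; 5, DMPU, −78 to −30 °C
Reagents that add atoms: none
Why: Kinetic α′-deprotonation of the cyclopentenone and SN2 enolate alkylation with the allylic bromide, which enters trans to the neighbouring methyl group (this centre is planarised again in step 5).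

Step 5
Reactants: 6 (4R,5S)-5-(2-methoxyprop-2-en-1-yl)-4-methylcyclopent-2-en-1-one; 7 allyl bromide
Product: 9 (4R,5R)-5-allyl-4-methyl-5-(2-oxopropyl)cyclopent-2-en-1-one, via quaternary enol ether 8 (not isolated)
Conditions: LDA, THF, −78 °C; 7, DMPU, −78 to 0 °C; then 1 M aq oxalic acid, THF, rt
Reagents that add atoms: water O
Why: A second α′-enolate alkylation builds the quaternary centre (C1) with allyl bromide approaching anti to the adjacent methyl group, so the masked acetonyl arm ends cis to methyl, and mild acid hydrolysis of the enol ether then frees the methyl ketone.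

Step 6
Reactants: 9 (4R,5R)-5-allyl-4-methyl-5-(2-oxopropyl)cyclopent-2-en-1-one; 10 4-bromo-1,2-dimethoxybenzene
Product: 13 1-[(1R,4R,5R)-1-allyl-2-(tert-butyldimethylsilyloxy)-4-(3,4-dimethoxyphenyl)-5-methylcyclopent-2-en-1-yl]propan-2-one, via aryllithium 11 (not isolated), via diarylcuprate 12 (not isolated)
Conditions: 10, n-BuLi, THF, −78 °C; CuI (0.5 equiv), −40 °C; 9, −78 °C; TBSCl, HMPA, Et3N, −78 to 0 °C; aq NH4Cl
Reagents that add atoms: tert-butyldimethylsilyl chloride C[Si](C)(Cl)C(C)(C)C; n-butyllithium [Li]CCCC (Li of 11); copper(I) iodide [Cu]I (Cu of 12)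
Why: Gilman conjugate addition with O-silylation of the enolate puts the aryl group anti to the vicinal methyl group (sets C6), should spare the hindered saturated ketone at −78 °C, and gives the only possible silyl enol ether because the other α-carbon is quaternary.

Step 7
Reactants: 13 1-[(1R,4R,5R)-1-allyl-2-(tert-butyldimethylsilyloxy)-4-(3,4-dimethoxyphenyl)-5-methylcyclopent-2-en-1-yl]propan-2-one
Product: 15 1-diazo-3-[(1R,4R,5R)-1-allyl-2-(tert-butyldimethylsilyloxy)-4-(3,4-dimethoxyphenyl)-5-methylcyclopent-2-en-1-yl]propan-2-one, via trifluoroacetyl diketone 14 (not isolated)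
Conditions: LiHMDS, THF, −78 °C; CF3CO2CH2CF3; then MsN3, Et3N, MeCN, rt; aq NH4Cl
Reagents that add atoms: methanesulfonyl azide CS(=O)(=O)N=[N+]=[N-]; 2,2,2-trifluoroethyl trifluoroacetate O=C(OCC(F)(F)F)C(F)(F)F (atoms only in 14)
Why: Detrifluoroacetylative (Regitz-type) diazo transfer: kinetic deprotonation at the methyl group of the only free ketone, trifluoroacetylation and reaction with the sulfonyl azide give the terminal α-diazoketone under conditions a TBS enol ether tolerates; no stereocentre is touched.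

Step 8
Reactants: 15 1-diazo-3-[(1R,4R,5R)-1-allyl-2-(tert-butyldimethylsilyloxy)-4-(3,4-dimethoxyphenyl)-5-methylcyclopent-2-en-1-yl]propan-2-one
Product: 16 (1S,2S,5R,6R,7R,8R)-5-allyl-1-(tert-butyldimethylsilyloxy)-7-(3,4-dimethoxyphenyl)-6-methyltricyclo[3.3.0.0^2,8]octan-3-one
Conditions: Rh2(cap)4 (1 mol %), CH2Cl2, reflux, slow addition of 15
Reagents that add atoms: none
Why: Rh(II)-carbenoid intramolecular cyclopropanation of a 1-diazo-3-(cyclopent-2-enyl)propan-2-one is the classical entry to tricyclo[3.3.0.0^2,8]octan-3-ones; the short tether lets the carbene reach only the ring face that carries it (cis to methyl, anti to aryl), which sets C5, and the electron-rich silyl enol ether should outrun the allyl group, helped by a carboxamidate catalyst that disfavours C–H insertion.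

Step 9
Reactants: 16 (1S,2S,5R,6R,7R,8R)-5-allyl-1-(tert-butyldimethylsilyloxy)-7-(3,4-dimethoxyphenyl)-6-methyltricyclo[3.3.0.0^2,8]octan-3-one
Product: 18 (1R,4R,5R,6R,7R)-1-allyl-6-(3,4-dimethoxyphenyl)-4-hydroxy-7-methylbicyclo[3.2.1]octane-3,8-dione, via C4 enolate 17 (not isolated)
Conditions: TASF, THF, −78 to −40 °C; 2-(phenylsulfonyl)-3-phenyloxaziridine, −78 °C; AcOH, −78 °C
Reagents that add atoms: 2-(phenylsulfonyl)-3-phenyloxaziridine O=S(=O)(N1OC1c1ccccc1)c1ccccc1; TASF CN(C)[S+](N(C)C)N(C)C.C[Si-](C)(C)(F)F (cation of 17)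
Why: Fluoride removes the silyl group, and the resulting cyclopropanolate is a strained aldolate (O–C8–C4–C3=O) that undergoes retro-aldol cleavage of C4–C8, so the cyclopentanone ring C1–C2–C3–C4–C8 takes up C5 and becomes the six-membered ring C1–C2–C3–C4–C5–C8 while C8 becomes the bridging ketone. The closest known reaction type is the fluoride-induced opening of 2-siloxycyclopropyl ketones and esters (donor–acceptor cyclopropanes) to 1,4-dicarbonyl enolates that are trapped in situ by electrophiles, combined here with Davis oxaziridine hydroxylation of an enolate. No ring is closed by bond formation: the cyclopropane and the cyclopentanone merge by loss of their shared bond, which turns the tricyclo[3.3.0.0^2,8]octane into the bicyclo[3.2.1]octane. C1, C5, C6 and C7 are carried over unchanged, and the only new centre, the C4 carbinol, should arise by attack on the exo face (the side of the C8 bridge, away from the endo methyl group) and is erased in step 10. The step needs bond selectivity and enolate regiochemistry: only C4–C8 joins the oxygen-bearing donor carbon to the acyl-bearing carbon, so C5–C8 and C4–C5 stay, and the enolate is born at C3=C4, cannot move toward the bridgehead C5, and moves only slowly toward C2 at −78 °C. The cold acidic quench limits retro-aldol loss of the C4 alkoxide.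

Step 10
Reactants: 18 (1R,4R,5R,6R,7R)-1-allyl-6-(3,4-dimethoxyphenyl)-4-hydroxy-7-methylbicyclo[3.2.1]octane-3,8-dione
Product: 19 (1S,5S,6R,7R)-1-allyl-6-(3,4-dimethoxyphenyl)-3-hydroxy-7-methylbicyclo[3.2.1]oct-2-ene-4,8-dione
Conditions: Dess–Martin periodinane, CH2Cl2, 0 °C to rt
Reagents that add atoms: none
Why: Dess–Martin oxidation of the acyloin gives the 3,4-diketone, which can enolise only toward C2 because C5 is a bridgehead (Bredt), so a single diosphenol should result and the C4 centre disappears.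

Step 11
Reactants: 19 (1S,5S,6R,7R)-1-allyl-6-(3,4-dimethoxyphenyl)-3-hydroxy-7-methylbicyclo[3.2.1]oct-2-ene-4,8-dione
Product: 20 kadsurenin D, (1S,5S,6R,7R)-1-allyl-6-(3,4-dimethoxyphenyl)-3-methoxy-7-methylbicyclo[3.2.1]oct-2-ene-4,8-dione
Conditions: TMSCHN2, toluene–MeOH (4:1), 0 °C
Reagents that add atoms: (trimethylsilyl)diazomethane C[Si](C)(C)C=[N+]=[N-]
Why: Diazomethane-type O-methylation of the acidic diosphenol hydroxyl runs without base, which spares the non-enolisable β-diketone from retro-Claisen cleavage; no stereocentre is touched.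

**Compound list**
1 | (S)-4-(tert-butyldimethylsilyloxy)cyclopent-2-en-1-one | O=C1C=C[C@@H](O[Si](C)(C)C(C)(C)C)C1 | starting material
2 | (3S,4S)-4-(tert-butyldimethylsilyloxy)-3-methylcyclopentan-1-one | O=C1C[C@H](C)[C@@H](O[Si](C)(C)C(C)(C)C)C1 | intermediate
3 | (S)-4-methylcyclopent-2-en-1-one | O=C1C=C[C@@H](C)C1 | intermediate
4 | 2-methoxypropene | C=C(C)OC | starting material
5 | 3-bromo-2-methoxyprop-1-ene | COC(=C)CBr | intermediate
6 | (4R,5S)-5-(2-methoxyprop-2-en-1-yl)-4-methylcyclopent-2-en-1-one | O=C1C=C[C@@H](C)[C@@H]1CC(=C)OC | intermediate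
7 | allyl bromide | C=CCBr | starting material
8 | (4R,5R)-5-allyl-5-(2-methoxyprop-2-en-1-yl)-4-methylcyclopent-2-en-1-one | O=C1C=C[C@@H](C)[C@@]1(CC=C)CC(=C)OC | intermediate
9 | (4R,5R)-5-allyl-4-methyl-5-(2-oxopropyl)cyclopent-2-en-1-one | O=C1C=C[C@@H](C)[C@@]1(CC=C)CC(C)=O | intermediate
10 | 4-bromo-1,2-dimethoxybenzene | COc1ccc(Br)cc1OC | starting material
11 | 3,4-dimethoxyphenyllithium | [Li]c1ccc(OC)c(OC)c1 | intermediate
12 | lithium bis(3,4-dimethoxyphenyl)cuprate | [Li+].COc1ccc([Cu-]c2ccc(OC)c(OC)c2)cc1OC | intermediate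
13 | 1-[(1R,4R,5R)-1-allyl-2-(tert-butyldimethylsilyloxy)-4-(3,4-dimethoxyphenyl)-5-methylcyclopent-2-en-1-yl]propan-2-one | CC(=O)C[C@@]1(CC=C)C(O[Si](C)(C)C(C)(C)C)=C[C@H](c2ccc(OC)c(OC)c2)[C@H]1C | intermediate
14 | 1,1,1-trifluoro-5-[(1R,4R,5R)-1-allyl-2-(tert-butyldimethylsilyloxy)-4-(3,4-dimethoxyphenyl)-5-methylcyclopent-2-en-1-yl]pentane-2,4-dione | FC(F)(F)C(=O)CC(=O)C[C@@]1(CC=C)C(O[Si](C)(C)C(C)(C)C)=C[C@H](c2ccc(OC)c(OC)c2)[C@H]1C | intermediate
15 | 1-diazo-3-[(1R,4R,5R)-1-allyl-2-(tert-butyldimethylsilyloxy)-4-(3,4-dimethoxyphenyl)-5-methylcyclopent-2-en-1-yl]propan-2-one | [N-]=[N+]=CC(=O)C[C@@]1(CC=C)C(O[Si](C)(C)C(C)(C)C)=C[C@H](c2ccc(OC)c(OC)c2)[C@H]1C | intermediate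
16 | (1S,2S,5R,6R,7R,8R)-5-allyl-1-(tert-butyldimethylsilyloxy)-7-(3,4-dimethoxyphenyl)-6-methyltricyclo[3.3.0.0^2,8]octan-3-one | O=C1C[C@]2(CC=C)[C@H](C)[C@@H](c4ccc(OC)c(OC)c4)[C@@H]3[C@H]1[C@]23O[Si](C)(C)C(C)(C)C | intermediate
17 | tris(dimethylamino)sulfonium C3=C4 enolate of the ring-expanded 3,8-dione | C=CC[C@]12CC([O-])=C[C@H](C1=O)[C@H](c1ccc(OC)c(OC)c1)[C@H]2C.CN(C)[S+](N(C)C)N(C)C | intermediate
18 | (1R,4R,5R,6R,7R)-1-allyl-6-(3,4-dimethoxyphenyl)-4-hydroxy-7-methylbicyclo[3.2.1]octane-3,8-dione | C=CC[C@]12CC(=O)[C@H](O)[C@H](C1=O)[C@H](c1ccc(OC)c(OC)c1)[C@H]2C | intermediate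
19 | (1S,5S,6R,7R)-1-allyl-6-(3,4-dimethoxyphenyl)-3-hydroxy-7-methylbicyclo[3.2.1]oct-2-ene-4,8-dione | C=CC[C@]12C=C(O)C(=O)[C@H](C1=O)[C@H](c1ccc(OC)c(OC)c1)[C@H]2C | intermediate
20 | kadsurenin D | C=CC[C@]12C=C(OC)C(=O)[C@H](C1=O)[C@H](c1ccc(OC)c(OC)c1)[C@H]2C | target

**Count:** 11 steps in total. The longest linear sequence is 10 steps (steps 1, 2, 4–11).

**Steps most likely to fail**

Step 9. What may go wrong: early protonation or equilibration of the fluoride-generated enolate, or retro-aldol opening of the C4 alkoxide before the quench. The fallback sets out from 16. Protic desilylation with Et3N·3HF in THF triggers the same ring expansion, but the enolate is simply protonated, giving (1R,5S,6R,7R)-1-allyl-6-(3,4-dimethoxyphenyl)-7-methylbicyclo[3.2.1]octane-3,8-dione F1. Kinetic enolisation with LiHMDS and TMSCl at −78 °C should occur at C4, because C2 is neopentyl, and gives (1R,5R,6R,7R)-1-allyl-6-(3,4-dimethoxyphenyl)-7-methyl-3-(trimethylsilyloxy)bicyclo[3.2.1]oct-3-en-8-one F2. Rubottom oxidation with dimethyldioxirane and a mildly acidic work-up installs the C4 hydroxyl under non-basic conditions. The route is rejoined at 18.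

Step 6. What may go wrong: 1,2-attack of the aryl-metal species on the side-chain ketone, or aldol attack of the intermediate enolate on it before silylation. The fallback sets out from 8, which is isolated by leaving out the acid treatment of step 5. The same cuprate addition and TBSCl trap then give the bis(enol ether) tert-butyl{[(3R,4R,5R)-5-allyl-3-(3,4-dimethoxyphenyl)-5-(2-methoxyprop-2-en-1-yl)-4-methylcyclopent-1-en-1-yl]oxy}dimethylsilane F3, with no free ketone present. PPTS in wet acetone at 0 °C should cleave only the much more labile 2-methoxypropenyl ether. The route is rejoined at 13.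

Step 4. What may go wrong: decomposition of the labile bromide 5, or proton transfer between enolate and product that leads to over-alkylation. The fallback sets out from 3 and makes step 3 unnecessary. A robust alkyne serves as the acetonyl equivalent. LDA and 3-bromo-1-(trimethylsilyl)propyne give (4R,5S)-4-methyl-5-[3-(trimethylsilyl)prop-2-yn-1-yl]cyclopent-2-en-1-one F4. A second LDA alkylation with 7 gives (4R,5R)-5-allyl-4-methyl-5-[3-(trimethylsilyl)prop-2-yn-1-yl]cyclopent-2-en-1-one F5. Gold(I)-catalysed Markovnikov hydration with protodesilylation ((Ph3P)AuCl, AgOTf, MeOH–H2O) gives the methyl ketone. The route is rejoined at 9.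

**Further compounds**
F1 | step 9 | (1R,5S,6R,7R)-1-allyl-6-(3,4-dimethoxyphenyl)-7-methylbicyclo[3.2.1]octane-3,8-dione | C=CC[C@]12CC(=O)C[C@H](C1=O)[C@H](c1ccc(OC)c(OC)c1)[C@H]2C
F2 | step 9 | (1R,5R,6R,7R)-1-allyl-6-(3,4-dimethoxyphenyl)-7-methyl-3-(trimethylsilyloxy)bicyclo[3.2.1]oct-3-en-8-one | C=CC[C@]12CC(O[Si](C)(C)C)=C[C@H](C1=O)[C@H](c1ccc(OC)c(OC)c1)[C@H]2C
F3 | step 6 | tert-butyl{[(3R,4R,5R)-5-allyl-3-(3,4-dimethoxyphenyl)-5-(2-methoxyprop-2-en-1-yl)-4-methylcyclopent-1-en-1-yl]oxy}dimethylsilane | C=C(OC)C[C@@]1(CC=C)C(O[Si](C)(C)C(C)(C)C)=C[C@H](c2ccc(OC)c(OC)c2)[C@H]1C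
F4 | step 4 | (4R,5S)-4-methyl-5-[3-(trimethylsilyl)prop-2-yn-1-yl]cyclopent-2-en-1-one | O=C1C=C[C@@H](C)[C@@H]1CC#C[Si](C)(C)C
F5 | step 4 | (4R,5R)-5-allyl-4-methyl-5-[3-(trimethylsilyl)prop-2-yn-1-yl]cyclopent-2-en-1-one | O=C1C=C[C@@H](C)[C@@]1(CC=C)CC#C[Si](C)(C)C
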